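**Retrosynthetic overview**

1. Feature: in the core (chromanone numbering) the CO2H carbon lies one CH2 beyond the benzylic CH that joins phenyl to C8, and the C7 oxygen is ortho to C8. The arm is therefore a C8 1-phenylvinyl group plus CO, closed on O7 as a six-membered lactone (a 4-phenyl-3,4-dihydrocoumarin) that also masks O7 and the acid until the end.
2. Ring order: pyranone first (phloroglucinol + tigloyl chloride; quinine oxa-Michael sets C2, epimerisation sets C3), then C8 iodination and Suzuki vinylation, then the lactone by Pd–H cyclocarbonylation. The vinyl group is brought in by cross-coupling so that the chromanone ketone never meets an olefination reagent.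
3. C6 side chain: iodination of the lactone at its only free ring CH, then Negishi coupling with the cyclobutylmethylzinc made from (−)-verbenone (RuO4 cleavage, Wittig, reduction, iodide).
4. End game: lactone methanolysis frees O7; Pd-catalysed dearomatising prenylation creates quaternary C6; saponification gives the acid.

Key step: step 7

Remark 1: the target is drawn as one enol tautomer of a 2-acylcyclohexane-1,3-dione; the route delivers this acid, which is free to equilibrate among its enol forms.
Remark 2: the sense of induction of the cinchona catalyst (step 2) and of the chiral phosphine (step 15) is assigned by analogy; the antipode named is the expected one and the other is taken if a pilot run shows the opposite sense. In step 7 the diphosphine enantiomer that leads to 10S is assigned by a pilot run.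

**Route**

Step 1
Reactants: 1 phloroglucinol; 2 tigloyl chloride ((E)-2-methylbut-2-enoyl chloride)
Product: 3 (E)-2-methyl-1-(2,4,6-trihydroxyphenyl)but-2-en-1-one
Conditions: AlCl3 (3.5 equiv), PhNO2/CH2Cl2, 0 °C to rt, cold aq. HCl
Reagents that add atoms: none
Why: Friedel–Crafts C-acylation of the symmetric triol, whose three ring CH are equivalent so only one ketone can form; low temperature and short reaction time should keep the E-enone open, and any racemic chromanone from acid-induced closure is removed here.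

Step 2
Reactants: 3 (E)-2-methyl-1-(2,4,6-trihydroxyphenyl)but-2-en-1-one
Product: 4 (2R,3S)-5,7-dihydroxy-2,3-dimethylchroman-4-one (2,3-cis)
Conditions: (−)-quinine (20 mol %), PhCl (a little THF for solubility), 15 °C
Reagents that add atoms: none
Why: cinchona-alkaloid-catalysed asymmetric intramolecular oxa-Michael addition of an o-tigloylphenol, in which the quinine-bound phenoxide adds to one enone face to set C2 (R) and kinetic protonation of the enol gives the cis isomer; the two ortho hydroxyls are equivalent, so one constitution results.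

Step 3
Reactants: 4 (2R,3S)-5,7-dihydroxy-2,3-dimethylchroman-4-one
Product: 5 (2R,3S)-5,7-bis(tert-butyldimethylsilyloxy)-2,3-dimethylchroman-4-one
Conditions: TBSOTf (2.5 equiv), 2,6-lutidine (4 equiv), CH2Cl2, 0 °C to rt
Reagents that add atoms: tert-butyldimethylsilyl triflate, CC(C)(C)[Si](C)(C)OS(=O)(=O)C(F)(F)F
Why: O-silylation with a silyl triflate and a hindered base should cap both phenols, the hydrogen-bonded 5-OH included, without basic conditions that could open the pyranone; the two bulky ethers provide the steric bias used in step 5.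

Step 4
Reactants: 5 (2R,3S)-5,7-bis(tert-butyldimethylsilyloxy)-2,3-dimethylchroman-4-one
Product: 6 (2R,3R)-5,7-bis(tert-butyldimethylsilyloxy)-2,3-dimethylchroman-4-one (2,3-trans)
Conditions: MgI2 (1.5 equiv), Et3N (3 equiv), CH2Cl2/THF, rt; pH 7 buffer
Reagents that add atoms: none
Why: magnesium-assisted soft enolisation epimerises only C3 toward the more stable trans (diequatorial) isomer, while C2 is kept because the chelated magnesium enolate should not expel the aryloxide; remaining cis isomer is separated and resubmitted.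

Step 5
Reactants: 6 (2R,3R)-5,7-bis(tert-butyldimethylsilyloxy)-2,3-dimethylchroman-4-one
Product: 7 (2R,3R)-5,7-bis(tert-butyldimethylsilyloxy)-8-iodo-2,3-dimethylchroman-4-one
Conditions: NIS (1.05 equiv), cat. TFA, MeCN, 0 °C
Reagents that add atoms: N-iodosuccinimide, O=C1CCC(=O)N1I
Why: electrophilic aromatic iodination, expected at C8 (between the ring oxygen and one silyloxy group, para to O5) because C6 lies between two silyloxy groups, the 5-O-silyl group being turned toward C6 by the peri carbonyl.

Step 6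
Reactants: 7 (2R,3R)-5,7-bis(tert-butyldimethylsilyloxy)-8-iodo-2,3-dimethylchroman-4-one; 8 4,4,5,5-tetramethyl-2-(1-phenylvinyl)-1,3,2-dioxaborolane
Product: 10 (2R,3R)-5,7-dihydroxy-2,3-dimethyl-8-(1-phenylvinyl)chroman-4-one, via iodo diol 9 (not isolated)
Conditions: TBAF (2.4 equiv), AcOH (2.4 equiv), THF, 0 °C; then 8 (1.5 equiv), Pd(OAc)2 (5 mol %), SPhos (10 mol %), K2CO3 (4 equiv), dioxane/H2O, 70 °C
Reagents that add atoms: none
Why: buffered fluoride desilylation followed by Suzuki–Miyaura coupling of the hindered o-iodophenol with an α-substituted vinylboronate (biarylphosphine ligand); under the basic coupling conditions the 7-phenoxide turns the ketone into a vinylogous carboxylate, which should protect C3 and C2 from enolisation and ring opening.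

Step 7
Reactants: 10 (2R,3R)-5,7-dihydroxy-2,3-dimethyl-8-(1-phenylvinyl)chroman-4-one; 11 carbon monoxide
Product: 12 (2R,3R,10S)-5-hydroxy-2,3-dimethyl-10-phenyl-2,3,9,10-tetrahydro-4H,8H-pyrano[2,3-f]chromene-4,8-dione (the chromanone with a 4-phenyl-3,4-dihydrocoumarin lactone fused across O7–C8; chromanone C6 unsubstituted)
Conditions: Pd(OAc)2 (5 mol %), DTBM-SEGPHOS (6 mol %, the enantiomer appropriate for the 10S product), CO (20 bar), H2 (5 bar), toluene, 80 °C
Reagents that add atoms: none
Why: Proposed new method: a ligated Pd–H adds across the 1,1-disubstituted alkene with H to the diaryl carbon and Pd to the terminal CH2 (the other regiochemistry would need a quaternary benzylic palladium), CO inserts to give the acyl-palladium, and the C7 hydroxyl captures the acyl group and releases Pd–H, so that the CH2–C(=O), benzylic C–H and O7–acyl bonds are made in one operation. The closest known reaction type is the palladium-catalysed cyclocarbonylation of 2-vinyl- and 2-(1-methylvinyl)aryl phenols and anilines to six-membered lactones and lactams, including enantioselective variants with chiral diphosphines; an enantioselective reaction of a 1,1-diarylethylene on a hexasubstituted ring has not been shown. The lactone closes by 6-exo-trig attack of O7 on the acyl-palladium carbon. The benzylic stereocentre (C10, S) is set in the hydropalladation by the chiral diphosphine, helped by coordination of O7 to palladium, which fixes the oxygenated ring relative to phenyl; since C2 and C3 are already fixed the two outcomes are diastereomers, so a minor isomer can be removed by chromatography. The step needs terminal carbonylation (secured by the 1,1-disubstitution), lactonisation at O7 (the only hydroxyl ortho to C8, O1 being part of the pyranone) and carbonylation rather than hydrogenation (high CO to H2 ratio); no other alkene is present.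

Step 8
Reactants: 12 (2R,3R,10S)-5-hydroxy-2,3-dimethyl-10-phenyl-2,3,9,10-tetrahydro-4H,8H-pyrano[2,3-f]chromene-4,8-dione
Product: 13 (2R,3R,10S)-5-hydroxy-6-iodo-2,3-dimethyl-10-phenyl-2,3,9,10-tetrahydro-4H,8H-pyrano[2,3-f]chromene-4,8-dione
Conditions: NIS (1.05 equiv), CH2Cl2/MeCN, 0 °C to rt
Reagents that add atoms: N-iodosuccinimide, O=C1CCC(=O)N1I
Why: electrophilic iodination at the only unsubstituted position of the oxygenated ring, ortho to the free 5-OH; the unactivated phenyl ring should not react.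

Step 9
Reactants: 14 (1S,5S)-(−)-verbenone
Product: 15 (1S,3R)-3-acetyl-2,2-dimethylcyclobutane-1-carboxylic acid (cis-pinononic acid)
Conditions: RuCl3·xH2O (2 mol %), NaIO4 (4.2 equiv), EtOAc/MeCN/H2O, rt
Reagents that add atoms: sodium periodate, [Na+].[O-]I(=O)(=O)=O; water, O
Why: RuO4 oxidative cleavage of the enone C=C, the α-keto acid formed losing CO2 to the acid; both ring stereocentres come unchanged from the bicycle and stay cis.

Step 10
Reactants: 15 (1S,3R)-3-acetyl-2,2-dimethylcyclobutane-1-carboxylic acid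
Product: 16 (1S,3S)-2,2-dimethyl-3-(prop-1-en-2-yl)cyclobutane-1-carboxylic acid
Conditions: Ph3PCH3Br (3.0 equiv), KOtBu (2.9 equiv), THF, 0 °C to rt; aq. citric acid
Reagents that add atoms: methyltriphenylphosphonium bromide, C[P+](c1ccccc1)(c1ccccc1)c1ccccc1.[Br-]
Why: Wittig methylenation of the methyl ketone as its carboxylate salt; ylide in slight excess over base and low temperature should limit epimerisation at the ketone α-carbon.

Step 11
Reactants: 16 (1S,3S)-2,2-dimethyl-3-(prop-1-en-2-yl)cyclobutane-1-carboxylic acid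
Product: 17 [(1S,3S)-2,2-dimethyl-3-(prop-1-en-2-yl)cyclobutyl]methanol
Conditions: LiAlH4 (2 equiv), THF, 0 °C to rt; Fieser work-up
Reagents that add atoms: none
Why: hydride reduction of the carboxylic acid to the primary alcohol; the isolated alkene is inert and no stereocentre is touched.

Step 12
Reactants: 17 [(1S,3S)-2,2-dimethyl-3-(prop-1-en-2-yl)cyclobutyl]methanol
Product: 18 (1S,3S)-1-(iodomethyl)-2,2-dimethyl-3-(prop-1-en-2-yl)cyclobutane
Conditions: I2 (1.2 equiv), PPh3 (1.2 equiv), imidazole (1.5 equiv), CH2Cl2, 0 °C to rt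
Reagents that add atoms: iodine, II
Why: Appel iodination by SN2 at the primary carbon, so no cation arises next to the strained ring.

Step 13
Reactants: 13 (2R,3R,10S)-5-hydroxy-6-iodo-2,3-dimethyl-10-phenyl-2,3,9,10-tetrahydro-4H,8H-pyrano[2,3-f]chromene-4,8-dione; 18 (1S,3S)-1-(iodomethyl)-2,2-dimethyl-3-(prop-1-en-2-yl)cyclobutane
Product: 21 (2R,3R,10S)-6-{[(1R,3S)-2,2-dimethyl-3-(prop-1-en-2-yl)cyclobutyl]methyl}-5-hydroxy-2,3-dimethyl-10-phenyl-2,3,9,10-tetrahydro-4H,8H-pyrano[2,3-f]chromene-4,8-dione, via alkyllithium 19 (not isolated), via alkylzinc chloride 20 (not isolated)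
Conditions: 18 (3 equiv), t-BuLi (6.1 equiv), Et2O/pentane, −78 °C; ZnCl2 (3.2 equiv), THF, −78 °C to rt; then 13, Pd(OAc)2 (4 mol %), SPhos (8 mol %), THF, 25 to 40 °C, slow addition of the zinc reagent
Reagents that add atoms: none
Why: lithium–iodine exchange and transmetalation to zinc, then Negishi sp3–sp2 coupling; the alkylzinc leaves the aryl lactone alone and, used in excess and added slowly, tolerates the chelated phenol, and the low-temperature exchange avoids radical or cationic species next to the cyclobutane, so its two stereocentres are kept.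

Step 14
Reactants: 21 (2R,3R,10S)-6-{[(1R,3S)-2,2-dimethyl-3-(prop-1-en-2-yl)cyclobutyl]methyl}-5-hydroxy-2,3-dimethyl-10-phenyl-2,3,9,10-tetrahydro-4H,8H-pyrano[2,3-f]chromene-4,8-dione
Product: 22 methyl (3S)-3-[(2R,3R)-6-{[(1R,3S)-2,2-dimethyl-3-(prop-1-en-2-yl)cyclobutyl]methyl}-5,7-dihydroxy-2,3-dimethyl-4-oxochroman-8-yl]-3-phenylpropanoate
Conditions: NaOMe (2.2 equiv), MeOH/THF, 0 °C; AcOH (2.2 equiv) at 0 °C; used directly
Reagents that add atoms: sodium methoxide, C[O-].[Na+]
Why: transesterification of the aryl lactone (phenoxide leaving group) to the methyl ester, which frees O7 and turns the ring into a 5,7-dihydroxy acylphloroglucinol-type nucleophile; as the bis-phenoxide the ketone is protected from enolisation.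

Step 15
Reactants: 22 methyl (3S)-3-[(2R,3R)-6-{[(1R,3S)-2,2-dimethyl-3-(prop-1-en-2-yl)cyclobutyl]methyl}-5,7-dihydroxy-2,3-dimethyl-4-oxochroman-8-yl]-3-phenylpropanoate; 23 prenyl acetate (3-methylbut-2-en-1-yl acetate)
Product: 24 methyl (3S)-3-[(2R,3R,6R)-6-{[(1R,3S)-2,2-dimethyl-3-(prop-1-en-2-yl)cyclobutyl]methyl}-5-hydroxy-2,3-dimethyl-6-(3-methylbut-2-en-1-yl)-4,7-dioxo-3,4,6,7-tetrahydro-2H-chromen-8-yl]-3-phenylpropanoate
Conditions: Pd2(dba)3·CHCl3 (2.5 mol %), (R,R)-DACH-phenyl Trost ligand (7.5 mol %), Cs2CO3 (1.2 equiv), THF, 0 °C to rt; aq. citric acid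
Reagents that add atoms: none
Why: Tsuji–Trost alkylative dearomatisation, the phenoxide attacking the π-prenyl palladium at its unsubstituted terminus through C6 (flanked by both oxygens, whereas C8 carries the bulky diarylmethyl-type group and O-allylation is reversible under Pd(0)); the chiral ligand pocket, not the distant substrate stereocentres, is relied on to select the C6 face (6R), and the C6 epimers are diastereomers that can be separated.

Step 16
Reactants: 24 methyl (3S)-3-[(2R,3R,6R)-6-{[(1R,3S)-2,2-dimethyl-3-(prop-1-en-2-yl)cyclobutyl]methyl}-5-hydroxy-2,3-dimethyl-6-(3-methylbut-2-en-1-yl)-4,7-dioxo-3,4,6,7-tetrahydro-2H-chromen-8-yl]-3-phenylpropanoate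
Product: 25 (3S)-3-[(2R,3R,6R)-6-{[(1R,3S)-2,2-dimethyl-3-(prop-1-en-2-yl)cyclobutyl]methyl}-5-hydroxy-2,3-dimethyl-6-(3-methylbut-2-en-1-yl)-4,7-dioxo-3,4,6,7-tetrahydro-2H-chromen-8-yl]-3-phenylpropanoic acid (CNP0103716.3)
Conditions: LiOH·H2O (4 equiv), THF/H2O, 0 °C to rt; 1 M HCl to pH 3
Reagents that add atoms: lithium hydroxide, [Li+].[OH-]
Why: saponification of the aliphatic methyl ester; the enolised triketone is present as its anion in base, which should shield the vinylogous ester of the pyranone and C3 from hydroxide.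

**Compound list**

1 | phloroglucinol | Oc1cc(O)cc(O)c1 | starting material
2 | tigloyl chloride | C/C=C(\C)C(=O)Cl | starting material
3 | (E)-2-methyl-1-(2,4,6-trihydroxyphenyl)but-2-en-1-one | C/C=C(\C)C(=O)c1c(O)cc(O)cc1O | intermediate
4 | (2R,3S)-5,7-dihydroxy-2,3-dimethylchroman-4-one | O=C1[C@@H](C)[C@@H](C)Oc2cc(O)cc(O)c12 | intermediate
5 | (2R,3S)-5,7-bis(tert-butyldimethylsilyloxy)-2,3-dimethylchroman-4-one | O=C1[C@@H](C)[C@@H](C)Oc2cc(O[Si](C)(C)C(C)(C)C)cc(O[Si](C)(C)C(C)(C)C)c12 | intermediate
6 | (2R,3R)-5,7-bis(tert-butyldimethylsilyloxy)-2,3-dimethylchroman-4-one | O=C1[C@H](C)[C@@H](C)Oc2cc(O[Si](C)(C)C(C)(C)C)cc(O[Si](C)(C)C(C)(C)C)c12 | intermediate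
7 | (2R,3R)-5,7-bis(tert-butyldimethylsilyloxy)-8-iodo-2,3-dimethylchroman-4-one | O=C1[C@H](C)[C@@H](C)Oc2c(I)c(O[Si](C)(C)C(C)(C)C)cc(O[Si](C)(C)C(C)(C)C)c12 | intermediate
8 | 4,4,5,5-tetramethyl-2-(1-phenylvinyl)-1,3,2-dioxaborolane | C=C(B1OC(C)(C)C(C)(C)O1)c1ccccc1 | starting material
9 | (2R,3R)-5,7-dihydroxy-8-iodo-2,3-dimethylchroman-4-one | O=C1[C@H](C)[C@@H](C)Oc2c(I)c(O)cc(O)c12 | intermediate
10 | (2R,3R)-5,7-dihydroxy-2,3-dimethyl-8-(1-phenylvinyl)chroman-4-one | C=C(c1ccccc1)c1c(O)cc(O)c2C(=O)[C@H](C)[C@@H](C)Oc12 | intermediate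
11 | carbon monoxide | [C-]#[O+] | starting material
12 | (2R,3R,10S)-5-hydroxy-2,3-dimethyl-10-phenyl-2,3,9,10-tetrahydro-4H,8H-pyrano[2,3-f]chromene-4,8-dione | O=C1C[C@@H](c2ccccc2)c2c(O1)cc(O)c1C(=O)[C@H](C)[C@@H](C)Oc21 | intermediate
13 | (2R,3R,10S)-5-hydroxy-6-iodo-2,3-dimethyl-10-phenyl-2,3,9,10-tetrahydro-4H,8H-pyrano[2,3-f]chromene-4,8-dione | O=C1C[C@@H](c2ccccc2)c2c(O1)c(I)c(O)c1C(=O)[C@H](C)[C@@H](C)Oc21 | intermediate
14 | (1S,5S)-(−)-verbenone | CC1=CC(=O)[C@H]2C[C@@H]1C2(C)C | starting material
15 | (1S,3R)-3-acetyl-2,2-dimethylcyclobutane-1-carboxylic acid | CC(=O)[C@@H]1C[C@H](C(=O)O)C1(C)C | intermediate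
16 | (1S,3S)-2,2-dimethyl-3-(prop-1-en-2-yl)cyclobutane-1-carboxylic acid | C=C(C)[C@@H]1C[C@H](C(=O)O)C1(C)C | intermediate
17 | [(1S,3S)-2,2-dimethyl-3-(prop-1-en-2-yl)cyclobutyl]methanol | C=C(C)[C@@H]1C[C@H](CO)C1(C)C | intermediate
18 | (1S,3S)-1-(iodomethyl)-2,2-dimethyl-3-(prop-1-en-2-yl)cyclobutane | C=C(C)[C@@H]1C[C@H](CI)C1(C)C | intermediate
19 | [(1S,3S)-2,2-dimethyl-3-(prop-1-en-2-yl)cyclobutyl]methyllithium | C=C(C)[C@@H]1C[C@H](C[Li])C1(C)C | intermediate
20 | [(1S,3S)-2,2-dimethyl-3-(prop-1-en-2-yl)cyclobutyl]methylzinc chloride | C=C(C)[C@@H]1C[C@H](C[Zn]Cl)C1(C)C | intermediate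
21 | (2R,3R,10S)-6-{[(1R,3S)-2,2-dimethyl-3-(prop-1-en-2-yl)cyclobutyl]methyl}-5-hydroxy-2,3-dimethyl-10-phenyl-2,3,9,10-tetrahydro-4H,8H-pyrano[2,3-f]chromene-4,8-dione | O=C1C[C@@H](c2ccccc2)c2c(O1)c(C[C@H]3C[C@@H](C(C)=C)C3(C)C)c(O)c1C(=O)[C@H](C)[C@@H](C)Oc21 | intermediate
22 | methyl (3S)-3-[(2R,3R)-6-{[(1R,3S)-2,2-dimethyl-3-(prop-1-en-2-yl)cyclobutyl]methyl}-5,7-dihydroxy-2,3-dimethyl-4-oxochroman-8-yl]-3-phenylpropanoate | COC(=O)C[C@@H](c1ccccc1)c1c(O)c(C[C@H]2C[C@@H](C(C)=C)C2(C)C)c(O)c2C(=O)[C@H](C)[C@@H](C)Oc12 | intermediate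
23 | prenyl acetate | CC(C)=CCOC(C)=O | starting material
24 | methyl (3S)-3-[(2R,3R,6R)-6-{[(1R,3S)-2,2-dimethyl-3-(prop-1-en-2-yl)cyclobutyl]methyl}-5-hydroxy-2,3-dimethyl-6-(3-methylbut-2-en-1-yl)-4,7-dioxo-3,4,6,7-tetrahydro-2H-chromen-8-yl]-3-phenylpropanoate | C=C(C)[C@@H]1C[C@H](C[C@@]2(CC=C(C)C)C(=O)C([C@@H](CC(=O)OC)c3ccccc3)=C3O[C@H](C)[C@@H](C)C(=O)C3=C2O)C1(C)C | intermediate
25 | (3S)-3-[(2R,3R,6R)-6-{[(1R,3S)-2,2-dimethyl-3-(prop-1-en-2-yl)cyclobutyl]methyl}-5-hydroxy-2,3-dimethyl-6-(3-methylbut-2-en-1-yl)-4,7-dioxo-3,4,6,7-tetrahydro-2H-chromen-8-yl]-3-phenylpropanoic acid | C=C(C)[C@@H]1C[C@H](C[C@@]2(CC=C(C)C)C(=O)C([C@@H](CC(=O)O)c3ccccc3)=C3O[C@H](C)[C@@H](C)C(=O)C3=C2O)C1(C)C | target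

**Step count and risks**

Total steps: 16. Longest linear sequence: 12 steps (steps 1 to 8, then 13 to 16, from phloroglucinol); the verbenone branch is steps 9 to 12.

Most likely to fail:

1. Step 7 (proposed new method). The catalyst may fail to distinguish the two aryl groups in the hydropalladation (low face selectivity), or the electron-rich alkene may be hydrogenated or oligomerised before carbonylation. Fallback, by known chemistry: setting out from 7, buffered desilylation gives 9. Heck coupling of 9 with methyl acrylate (Pd(OAc)2, P(o-tol)3, Et3N, DMF, 90 °C) should give methyl (E)-3-[(2R,3R)-5,7-dihydroxy-2,3-dimethyl-4-oxochroman-8-yl]acrylate F1. Irradiation at 365 nm (E to Z isomerisation, then spontaneous lactonisation with loss of methanol) should give the coumarin (2R,3R)-5-hydroxy-2,3-dimethyl-2,3-dihydro-4H,8H-pyrano[2,3-f]chromene-4,8-dione F2. Rhodium-catalysed asymmetric 1,4-addition of phenylboronic acid to this coumarin (Rh(acac)(C2H4)2, (S)-SEGPHOS, dioxane/H2O, 60 °C) then sets the benzylic centre and returns to the route at 12.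

2. Step 15. The ligand may not override, or find a matched pairing with, the existing stereocentres, giving poor facial selectivity at C6; O-prenylation may also compete. Fallback: from 22, ion-pair-controlled SN2 alkylation with prenyl bromide under chiral phase-transfer catalysis (N-(9-anthracenylmethyl)cinchonidinium bromide or its cinchoninium pseudo-enantiomer, CsOH·H2O, toluene/CH2Cl2, −40 °C) leads directly to 24, with no compound outside the list (F0). The C6 epimers are diastereomers, so any remaining minor epimer is removed by preparative HPLC.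

3. Step 5. Iodination may not discriminate C8 from C6 well enough. Fallback: the halogen is placed before the pyranone is closed, so that the one free, chelated hydroxyl, which later becomes O1, directs it. From 3, TBSOTf (2.05 equiv) and 2,6-lutidine in CH2Cl2 at −78 °C should give (E)-1-[2,4-bis(tert-butyldimethylsilyloxy)-6-hydroxyphenyl]-2-methylbut-2-en-1-one F3. NIS then iodinates ortho to the free hydroxyl (the other ring CH lies between two silyloxy groups) to (E)-1-[4,6-bis(tert-butyldimethylsilyloxy)-2-hydroxy-3-iodophenyl]-2-methylbut-2-en-1-one F4. Quinine-catalysed oxa-Michael closure through the only free hydroxyl gives (2R,3S)-5,7-bis(tert-butyldimethylsilyloxy)-8-iodo-2,3-dimethylchroman-4-one F5, and MgI2/Et3N epimerisation at C3 returns to the route at 7.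

**Further compounds**

F1 | step 7 | methyl (E)-3-[(2R,3R)-5,7-dihydroxy-2,3-dimethyl-4-oxochroman-8-yl]acrylate | COC(=O)/C=C/c1c(O)cc(O)c2C(=O)[C@H](C)[C@@H](C)Oc12
F2 | step 7 | (2R,3R)-5-hydroxy-2,3-dimethyl-2,3-dihydro-4H,8H-pyrano[2,3-f]chromene-4,8-dione | O=C1C=Cc2c(O1)cc(O)c1C(=O)[C@H](C)[C@@H](C)Oc21
F0 | step 15 | none | none
F3 | step 5 | (E)-1-[2,4-bis(tert-butyldimethylsilyloxy)-6-hydroxyphenyl]-2-methylbut-2-en-1-one | C/C=C(\C)C(=O)c1c(O)cc(O[Si](C)(C)C(C)(C)C)cc1O[Si](C)(C)C(C)(C)C
F4 | step 5 | (E)-1-[4,6-bis(tert-butyldimethylsilyloxy)-2-hydroxy-3-iodophenyl]-2-methylbut-2-en-1-one | C/C=C(\C)C(=O)c1c(O)c(I)c(O[Si](C)(C)C(C)(C)C)cc1O[Si](C)(C)C(C)(C)C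
F5 | step 5 | (2R,3S)-5,7-bis(tert-butyldimethylsilyloxy)-8-iodo-2,3-dimethylchroman-4-one | O=C1[C@@H](C)[C@@H](C)Oc2c(I)c(O[Si](C)(C)C(C)(C)C)cc(O[Si](C)(C)C(C)(C)C)c12
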